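**Retrosynthetic overview**
1. C5–OOH and C4=C15 are unveiled last by a singlet-oxygen ene reaction on the C4=C5 alkene of a 3β-acyloxy-eudesm-4-ene; O3 comes from an enone carbonyl, the 8β-acetate from a C8 ketone, and the acrylate (C11=C13, C12) from a C11 malonate by decarboxylative methylenation.
2. Key disconnection C9–C10: ring B (C5–C10) is closed onto an intact aromatic ring A by acid-promoted dearomatising C-alkylation of a phenol by a diazoketone (C8 carbonyl, C9 diazo carbon), which creates the quaternary C10 and the 1,4-dien-3-one in one operation.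
3. Enabling feature: in ring A (C1–C5, C10) the methyl-bearing C10 is para to the oxygen on C3 and C4 carries C15, so ring A is a masked 2,4-dimethylphenol whose dearomatised form keeps exactly the C3 carbonyl and the C4=C5 alkene the endgame needs; C9 lies next to oxygenated C8 and can therefore arrive as a diazomethyl ketone.
4. The acyclic precursor has a single stereocentre (C7), set by enantioselective organocatalytic α-alkylation of a 3-arylpropanal with a bromomalonate; the arene comes from 2-bromo-m-xylene (acylation, Baeyer–Villiger oxidation, Negishi coupling).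
5. Ring order: ring A is present from the start as the benzene ring; ring B is formed in step 7; no further ring is made.

Key step: step 7

Remark: di-tert-butyl 2-bromopropanedioate (7) and the organozinc 4 are taken as catalogue reagents (7 is otherwise one bromination away from di-tert-butyl malonate); eudesmane numbering (C1–C15) is used for all locants and α/β descriptors.

**Route**

Step 1
Reactants: 1 2-bromo-1,3-dimethylbenzene
Product: 2 1-(3-bromo-2,4-dimethylphenyl)ethan-1-one
Conditions: AcCl, AlCl3, CH2Cl2, 0 °C to rt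
Reagents that add atoms: acetyl chloride, CC(Cl)=O
Why: Friedel–Crafts acylation should take place at the ring position that is ortho to one methyl, para to the other and meta to bromine, the only other free position being meta to both methyl groups.

Step 2
Reactants: 2 1-(3-bromo-2,4-dimethylphenyl)ethan-1-one
Product: 3 3-bromo-2,4-dimethylphenyl acetate
Conditions: mCPBA, CF3CO2H (cat.), CH2Cl2, rt
Reagents that add atoms: 3-chloroperoxybenzoic acid, OOC(=O)c1cccc(Cl)c1
Why: Baeyer–Villiger oxidation with migration of the electron-rich, ortho-substituted aryl group should install the future O3 directly as its acetate, which then serves as the phenol protecting group.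

Step 3
Reactants: 3 3-bromo-2,4-dimethylphenyl acetate; 4 [2-(1,3-dioxolan-2-yl)ethyl]zinc bromide
Product: 6 2,4-dimethyl-3-(3-oxopropyl)phenyl acetate, via dioxolane acetal 5 (not isolated)
Conditions: Pd(OAc)2 (2 mol%), SPhos (4 mol%), THF, 60 °C; then 1 M HCl, THF, rt
Reagents that add atoms: water, O
Why: Negishi coupling of the di-ortho-substituted aryl bromide with a primary alkylzinc reagent under a bulky biarylphosphine ligand should form the C5–C6 bond without touching the aryl acetate, and the acidic work-up hydrolyses the dioxolane to the aldehyde.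

Step 4
Reactants: 6 2,4-dimethyl-3-(3-oxopropyl)phenyl acetate; 7 di-tert-butyl 2-bromopropanedioate
Product: 8 di-tert-butyl 2-[(2R)-1-(3-acetoxy-2,6-dimethylphenyl)-3-oxopropan-2-yl]propanedioate
Conditions: Ru(bpy)3Cl2 (0.5 mol%), trans-2-tert-butyl-3,5-dimethylimidazolidin-4-one triflate salt (20 mol%, the enantiomer that gives the 2R aldehyde), 2,6-lutidine, DMF, visible light, 23 °C
Reagents that add atoms: none
Why: Enantioselective organocatalytic photoredox α-alkylation of an aldehyde (the malonyl radical adds to the chiral enamine) should form the C7–C11 bond, the C7 stereocentre being set by the imidazolidinone, which shields one enamine face.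

Step 5
Reactants: 8 di-tert-butyl 2-[(2R)-1-(3-acetoxy-2,6-dimethylphenyl)-3-oxopropan-2-yl]propanedioate
Product: 9 (2R)-2-[(3-acetoxy-2,6-dimethylphenyl)methyl]-4-tert-butoxy-3-(tert-butoxycarbonyl)-4-oxobutanoic acid
Conditions: NaClO2, NaH2PO4, 2-methylbut-2-ene, t-BuOH/H2O, 0 °C to rt
Reagents that add atoms: sodium chlorite, [Na+].[O-]Cl=O
Why: Pinnick oxidation under buffered conditions should convert the α-branched aldehyde into the acid (C8) without epimerising C7 and without affecting the aryl acetate or the tert-butyl esters.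

Step 6
Reactants: 9 (2R)-2-[(3-acetoxy-2,6-dimethylphenyl)methyl]-4-tert-butoxy-3-(tert-butoxycarbonyl)-4-oxobutanoic acid
Product: 12 di-tert-butyl 2-[(2R)-4-diazo-1-(3-hydroxy-2,6-dimethylphenyl)-3-oxobutan-2-yl]propanedioate, via mixed carbonic anhydride 10 (not isolated), via acetoxy diazoketone 11 (not isolated)
Conditions: i-BuOCOCl, N-methylmorpholine, THF, −15 °C; CH2N2, Et2O, 0 °C; then K2CO3 (0.5 equiv), MeOH, 0 °C
Reagents that add atoms: diazomethane, C=[N+]=[N-]
Why: Acylation of diazomethane by the mixed anhydride (the first stage of an Arndt–Eistert sequence) should give the diazoketone with C7 intact because no ketene or enolate is involved, and mild methanolysis then frees the phenol while diazoketone and tert-butyl esters survive.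

Step 7
Reactants: 12 di-tert-butyl 2-[(2R)-4-diazo-1-(3-hydroxy-2,6-dimethylphenyl)-3-oxobutan-2-yl]propanedioate
Product: 13 di-tert-butyl 2-[(2R,4aS)-4a,8-dimethyl-3,7-dioxo-1,2,3,4,4a,7-hexahydronaphthalen-2-yl]propanedioate
Conditions: CF3CO2H (5 equiv), CH2Cl2 (0.01 M), −20 °C, short contact; aq. NaHCO3 quench
Reagents that add atoms: none
Why: Protonation of the diazo carbon C9 gives an α-keto diazonium ion that is displaced, with loss of N2, by the phenol carbon para to the hydroxyl (C10), and loss of the O–H proton from the hydroxy-stabilised cyclohexadienyl cation leaves the cross-conjugated cyclohexa-2,5-dienone. The closest known reaction type is the acid-promoted intramolecular C-alkylation of phenols by diazoketones, the dearomatising variant of the 2-tetralone synthesis from 4-aryl-1-diazobutan-2-ones. Ring B (C5–C10) closes by a 6-exo-tet displacement at C9 with participation of the ring carbon next to the tether (Ar2-6 mode), which makes C10 quaternary. The configuration at C10 is controlled by C7 through a chair-like transition state in which C8 is trigonal and the bulky bis(tert-butoxycarbonyl)methyl group is equatorial, so that C9 adds to the arene face that places the C14 methyl cis to the C7 substituent (both β). The step needs attack at C10 (para) and not at C4 (ortho), and ring closure in preference to capture of C9 by trifluoroacetate or an ester carbonyl; the para preference of hydroxyl-directed ipso attack (leading to the more stable cross-conjugated dienone), the two flanking methyl groups that hold the C6–C7 bond perpendicular to the ring with C9 over the π face, and the short low-temperature exposure in a poorly nucleophilic medium should secure this. The free hydroxyl on C3 is what allows the cation to collapse to the dienone, so the C3 carbonyl and the C4=C5 alkene needed later are delivered in the same operation.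

Step 8
Reactants: 13 di-tert-butyl 2-[(2R,4aS)-4a,8-dimethyl-3,7-dioxo-1,2,3,4,4a,7-hexahydronaphthalen-2-yl]propanedioate
Product: 14 di-tert-butyl 2-[(2R,4aR)-4a,8-dimethyl-3,7-dioxo-1,2,3,4,4a,5,6,7-octahydronaphthalen-2-yl]propanedioate
Conditions: H2 (1 atm), RhCl(PPh3)3 (5 mol%), benzene/EtOH, rt
Reagents that add atoms: none
Why: Homogeneous hydrogenation with RhCl(PPh3)3 should saturate only the disubstituted C1=C2 alkene of the cross-conjugated dienone, leaving the tetrasubstituted C4=C5 alkene and both ketones untouched.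

Step 9
Reactants: 14 di-tert-butyl 2-[(2R,4aR)-4a,8-dimethyl-3,7-dioxo-1,2,3,4,4a,5,6,7-octahydronaphthalen-2-yl]propanedioate
Product: 16 di-tert-butyl 2-[(2R,3R,4aR)-3-acetoxy-4a,8-dimethyl-7-oxo-1,2,3,4,4a,5,6,7-octahydronaphthalen-2-yl]propanedioate, via lithium alkoxide 15 (not isolated)
Conditions: LiBH(s-Bu)3 (1.1 equiv), THF, −78 °C; then Ac2O, DMAP, −78 °C to rt
Reagents that add atoms: acetic anhydride, CC(=O)OC(C)=O
Why: Substrate-controlled reduction by the bulky trialkylborohydride should reach only the saturated C8 ketone, from the equatorial direction because the β face is screened by the axial C10 methyl, giving the axial 8β-alkoxide that is acetylated in the same flask, while the tert-butyl esters prevent lactonisation onto C12.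

Step 10
Reactants: 16 di-tert-butyl 2-[(2R,3R,4aR)-3-acetoxy-4a,8-dimethyl-7-oxo-1,2,3,4,4a,5,6,7-octahydronaphthalen-2-yl]propanedioate
Product: 19 2-[(2R,3R,4aR)-3-acetoxy-4a,8-dimethyl-7-oxo-1,2,3,4,4a,5,6,7-octahydronaphthalen-2-yl]prop-2-enoic acid, via malonic acid 17 (not isolated), via Mannich base 18 (not isolated)
Conditions: CF3CO2H/CH2Cl2 (1:2), rt; evaporate; (CH2O)n, Et2NH, EtOAc, rt then reflux
Reagents that add atoms: formaldehyde (as paraformaldehyde), C=O
Why: Acidolysis of both tert-butyl esters followed by a Mannich reaction and decarboxylative elimination (decarboxylative methylenation of a substituted malonic acid) should give the C11=C13 acrylic acid under conditions that spare the enone and the 8-acetate, the acetate at O8 ruling out lactonisation.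

Step 11
Reactants: 19 2-[(2R,3R,4aR)-3-acetoxy-4a,8-dimethyl-7-oxo-1,2,3,4,4a,5,6,7-octahydronaphthalen-2-yl]prop-2-enoic acid
Product: 20 methyl 8β-acetoxy-3-oxoeudesma-4,11(13)-dien-12-oate
Conditions: MeI, KHCO3, DMF, rt
Reagents that add atoms: iodomethane, CI
Why: O-Alkylation of the carboxylate (SN2) should give the methyl ester without base strong enough to affect the acetate or the enone.

Step 12
Reactants: 20 methyl 8β-acetoxy-3-oxoeudesma-4,11(13)-dien-12-oate
Product: 21 methyl 8β-acetoxy-3β-hydroxyeudesma-4,11(13)-dien-12-oate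
Conditions: NaBH4, CeCl3·7H2O, MeOH, −78 to −40 °C
Reagents that add atoms: none
Why: Luche reduction should give clean 1,2-reduction of the enone with hydride delivered to the α face, anti to the axial C10 methyl, setting the pseudo-equatorial 3β-hydroxyl while acrylate and acetate are untouched.

Step 13
Reactants: 21 methyl 8β-acetoxy-3β-hydroxyeudesma-4,11(13)-dien-12-oate
Product: 22 methyl 8β-acetoxy-3β-(2-methylpropanoyloxy)eudesma-4,11(13)-dien-12-oate
Conditions: i-PrCOCl, pyridine, DMAP (cat.), CH2Cl2, 0 °C
Reagents that add atoms: 2-methylpropanoyl chloride, CC(C)C(Cl)=O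
Why: DMAP-catalysed acylation of the unhindered allylic alcohol should proceed with retention at C3.

Step 14
Reactants: 22 methyl 8β-acetoxy-3β-(2-methylpropanoyloxy)eudesma-4,11(13)-dien-12-oate
Product: 23 methyl 8β-acetoxy-5α-hydroperoxy-3β-(2-methylpropanoyloxy)eudesma-4(15),11(13)-dien-12-oate (CNP0244758.1)
Conditions: O2, visible light, 5,10,15,20-tetraphenylporphyrin (cat.), CH2Cl2, −20 °C
Reagents that add atoms: dioxygen, O=O
Why: The Schenck ene reaction of singlet oxygen with the electron-rich tetrasubstituted C4=C5 alkene should occur on the α face (the β face is blocked by the axial C10 methyl and the 8β-acetoxy group) with abstraction of a C15 hydrogen (the C3 hydrogen is deactivated by the geminal acyloxy group and the α hydrogen on C6 is equatorial), giving the 5α-hydroperoxide and the C4=C15 methylene, while the electron-poor acrylate is inert.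

**Compound list**
1 | 2-bromo-1,3-dimethylbenzene | Cc1cccc(C)c1Br | starting material
2 | 1-(3-bromo-2,4-dimethylphenyl)ethan-1-one | CC(=O)c1ccc(C)c(Br)c1C | intermediate
3 | 3-bromo-2,4-dimethylphenyl acetate | CC(=O)Oc1ccc(C)c(Br)c1C | intermediate
4 | [2-(1,3-dioxolan-2-yl)ethyl]zinc bromide | Br[Zn]CCC1OCCO1 | starting material
5 | 3-[2-(1,3-dioxolan-2-yl)ethyl]-2,4-dimethylphenyl acetate (not isolated) | CC(=O)Oc1ccc(C)c(CCC2OCCO2)c1C | intermediate
6 | 2,4-dimethyl-3-(3-oxopropyl)phenyl acetate | CC(=O)Oc1ccc(C)c(CCC=O)c1C | intermediate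
7 | di-tert-butyl 2-bromopropanedioate | CC(C)(C)OC(=O)C(Br)C(=O)OC(C)(C)C | starting material
8 | di-tert-butyl 2-[(2R)-1-(3-acetoxy-2,6-dimethylphenyl)-3-oxopropan-2-yl]propanedioate | CC(C)(C)OC(=O)C(C(=O)OC(C)(C)C)[C@H](C=O)Cc1c(C)ccc(OC(C)=O)c1C | intermediate
9 | (2R)-2-[(3-acetoxy-2,6-dimethylphenyl)methyl]-4-tert-butoxy-3-(tert-butoxycarbonyl)-4-oxobutanoic acid | CC(C)(C)OC(=O)C(C(=O)OC(C)(C)C)[C@H](C(=O)O)Cc1c(C)ccc(OC(C)=O)c1C | intermediate
10 | isobutyl carbonic mixed anhydride of acid 9 (not isolated) | CC(C)(C)OC(=O)C(C(=O)OC(C)(C)C)[C@H](C(=O)OC(=O)OCC(C)C)Cc1c(C)ccc(OC(C)=O)c1C | intermediate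
11 | di-tert-butyl 2-[(2R)-1-(3-acetoxy-2,6-dimethylphenyl)-4-diazo-3-oxobutan-2-yl]propanedioate (not isolated) | CC(C)(C)OC(=O)C(C(=O)OC(C)(C)C)[C@H](C(=O)C=[N+]=[N-])Cc1c(C)ccc(OC(C)=O)c1C | intermediate
12 | di-tert-butyl 2-[(2R)-4-diazo-1-(3-hydroxy-2,6-dimethylphenyl)-3-oxobutan-2-yl]propanedioate | CC(C)(C)OC(=O)C(C(=O)OC(C)(C)C)[C@H](C(=O)C=[N+]=[N-])Cc1c(C)ccc(O)c1C | intermediate
13 | di-tert-butyl 2-[(2R,4aS)-4a,8-dimethyl-3,7-dioxo-1,2,3,4,4a,7-hexahydronaphthalen-2-yl]propanedioate (7β-substituent, 10β-methyl) | CC(C)(C)OC(=O)C(C(=O)OC(C)(C)C)[C@H]1CC2=C(C)C(=O)C=C[C@]2(C)CC1=O | intermediate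
14 | di-tert-butyl 2-[(2R,4aR)-4a,8-dimethyl-3,7-dioxo-1,2,3,4,4a,5,6,7-octahydronaphthalen-2-yl]propanedioate | CC(C)(C)OC(=O)C(C(=O)OC(C)(C)C)[C@H]1CC2=C(C)C(=O)CC[C@]2(C)CC1=O | intermediate
15 | lithium 8β-alkoxide of di-tert-butyl 2-[(2R,3R,4aR)-3-hydroxy-4a,8-dimethyl-7-oxo-1,2,3,4,4a,5,6,7-octahydronaphthalen-2-yl]propanedioate (not isolated) | CC(C)(C)OC(=O)C(C(=O)OC(C)(C)C)[C@H]1CC2=C(C)C(=O)CC[C@]2(C)C[C@H]1[O-].[Li+] | intermediate
16 | di-tert-butyl 2-[(2R,3R,4aR)-3-acetoxy-4a,8-dimethyl-7-oxo-1,2,3,4,4a,5,6,7-octahydronaphthalen-2-yl]propanedioate (8β-acetate) | CC(C)(C)OC(=O)C(C(=O)OC(C)(C)C)[C@H]1CC2=C(C)C(=O)CC[C@]2(C)C[C@H]1OC(C)=O | intermediate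
17 | 2-[(2R,3R,4aR)-3-acetoxy-4a,8-dimethyl-7-oxo-1,2,3,4,4a,5,6,7-octahydronaphthalen-2-yl]propanedioic acid (not isolated) | OC(=O)C(C(=O)O)[C@H]1CC2=C(C)C(=O)CC[C@]2(C)C[C@H]1OC(C)=O | intermediate
18 | 2-[(2R,3R,4aR)-3-acetoxy-4a,8-dimethyl-7-oxo-1,2,3,4,4a,5,6,7-octahydronaphthalen-2-yl]-2-[(diethylamino)methyl]propanedioic acid (not isolated) | CCN(CC)CC(C(=O)O)(C(=O)O)[C@H]1CC2=C(C)C(=O)CC[C@]2(C)C[C@H]1OC(C)=O | intermediate
19 | 2-[(2R,3R,4aR)-3-acetoxy-4a,8-dimethyl-7-oxo-1,2,3,4,4a,5,6,7-octahydronaphthalen-2-yl]prop-2-enoic acid (8β-acetoxy-3-oxoeudesma-4,11(13)-dien-12-oic acid) | C=C(C(=O)O)[C@H]1CC2=C(C)C(=O)CC[C@]2(C)C[C@H]1OC(C)=O | intermediate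
20 | methyl 8β-acetoxy-3-oxoeudesma-4,11(13)-dien-12-oate | C=C(C(=O)OC)[C@H]1CC2=C(C)C(=O)CC[C@]2(C)C[C@H]1OC(C)=O | intermediate
21 | methyl 8β-acetoxy-3β-hydroxyeudesma-4,11(13)-dien-12-oate; methyl 2-[(2R,3R,4aR,7S)-3-acetoxy-7-hydroxy-4a,8-dimethyl-1,2,3,4,4a,5,6,7-octahydronaphthalen-2-yl]prop-2-enoate | C=C(C(=O)OC)[C@H]1CC2=C(C)[C@@H](O)CC[C@]2(C)C[C@H]1OC(C)=O | intermediate
22 | methyl 8β-acetoxy-3β-(2-methylpropanoyloxy)eudesma-4,11(13)-dien-12-oate | C=C(C(=O)OC)[C@H]1CC2=C(C)[C@@H](OC(=O)C(C)C)CC[C@]2(C)C[C@H]1OC(C)=O | intermediate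
23 | methyl 8β-acetoxy-5α-hydroperoxy-3β-(2-methylpropanoyloxy)eudesma-4(15),11(13)-dien-12-oate; methyl 2-[(2R,3R,4aR,7S,8aS)-3-acetoxy-8a-hydroperoxy-4a-methyl-8-methylidene-7-(2-methylpropanoyloxy)decahydronaphthalen-2-yl]prop-2-enoate | C=C(C(=O)OC)[C@H]1C[C@@]2(OO)C(=C)[C@@H](OC(=O)C(C)C)CC[C@]2(C)C[C@H]1OC(C)=O | target

**Step count and risk assessment**

Total step count: 14. Longest linear sequence: 14 steps (from 1; compounds 4 and 7 are bought).

Steps most likely to fail:

Step 7 (key step). The diazonium ion may be diverted before ring closure: solvolytic capture by trifluoroacetate, participation of a malonate carbonyl with loss of a tert-butyl group, or attack at the ortho carbon C4. Facial selectivity on the arene may also be incomplete, giving the C10 epimer. That epimer would have to be removed by chromatography at 13 before any basic treatment, because later equilibration at C7 would turn it into the enantiomeric series. Fallback, from 12 back to 13: the diazoketone 12 would be treated with one equivalent of dry HBr (Et2O, −30 °C) to give di-tert-butyl 2-[(2R)-4-bromo-1-(3-hydroxy-2,6-dimethylphenyl)-3-oxobutan-2-yl]propanedioate F1. Ring B would then be closed by anionic para-C-alkylation of the phenoxide (potassium tert-butoxide, t-BuOH, high dilution, rt), the classical base-mediated alkylative dearomatisation of a phenol by a tethered alkyl halide. The phenoxide carbon is then the only strong nucleophile present, and the closure rejoins the route at dienone 13.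

Step 14. Hydrogen abstraction may be poorly regioselective (from C6 or C3 in place of C15), or singlet oxygen may add in part to the β face. Fallback, from 22 back to 23: epoxidation of 22 with mCPBA on the open α face would give methyl 8β-acetoxy-4α,5α-epoxy-3β-(2-methylpropanoyloxy)eudesm-11(13)-en-12-oate F2. Base-promoted epoxide-to-allylic-alcohol isomerisation with diethylaluminium 2,2,6,6-tetramethylpiperidide, Et2Al(NC9H18), in benzene at 0 °C removes a proton from the C15 methyl and would give methyl 8β-acetoxy-5α-hydroxy-3β-(2-methylpropanoyloxy)eudesma-4(15),11(13)-dien-12-oate F3. Acid-catalysed perhydrolysis of this tertiary allylic alcohol (anhydrous H2O2 in Et2O, cat. TsOH, 0 °C) is expected to add from the α face and would return the target 23.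

Step 4. Enantioselectivity may erode through slow radical capture by the enamine with the bulky bromomalonate or through racemisation of the α-branched aldehyde. Fallback, from 6 back to 9: aldehyde 6 would be condensed with pyrrolidine to give 2,4-dimethyl-3-[(2E)-3-(pyrrolidin-1-yl)prop-2-en-1-yl]phenyl acetate F4. Stork enamine alkylation with 7 (MeCN, rt, then aqueous acetate buffer) would give racemic di-tert-butyl 2-[1-(3-acetoxy-2,6-dimethylphenyl)-3-oxopropan-2-yl]propanedioate F5, and Pinnick oxidation would give racemic 2-[(3-acetoxy-2,6-dimethylphenyl)methyl]-4-tert-butoxy-3-(tert-butoxycarbonyl)-4-oxobutanoic acid F6. Classical resolution by crystallisation with 1-phenylethylamine (whichever enantiomer pairs with the 2R acid) would give the 1-phenylethylammonium (2R)-carboxylate salt F7, and cold dilute HCl would release acid 9.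

**Further compounds**
F1 | step 7 | di-tert-butyl 2-[(2R)-4-bromo-1-(3-hydroxy-2,6-dimethylphenyl)-3-oxobutan-2-yl]propanedioate | CC(C)(C)OC(=O)C(C(=O)OC(C)(C)C)[C@H](C(=O)CBr)Cc1c(C)ccc(O)c1C
F2 | step 14 | methyl 8β-acetoxy-4α,5α-epoxy-3β-(2-methylpropanoyloxy)eudesm-11(13)-en-12-oate | C=C(C(=O)OC)[C@H]1C[C@]23O[C@]3(C)[C@@H](OC(=O)C(C)C)CC[C@]2(C)C[C@H]1OC(C)=O
F3 | step 14 | methyl 8β-acetoxy-5α-hydroxy-3β-(2-methylpropanoyloxy)eudesma-4(15),11(13)-dien-12-oate | C=C(C(=O)OC)[C@H]1C[C@@]2(O)C(=C)[C@@H](OC(=O)C(C)C)CC[C@]2(C)C[C@H]1OC(C)=O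
F4 | step 4 | 2,4-dimethyl-3-[(2E)-3-(pyrrolidin-1-yl)prop-2-en-1-yl]phenyl acetate | CC(=O)Oc1ccc(C)c(C/C=C/N2CCCC2)c1C
F5 | step 4 | racemic di-tert-butyl 2-[1-(3-acetoxy-2,6-dimethylphenyl)-3-oxopropan-2-yl]propanedioate | CC(C)(C)OC(=O)C(C(=O)OC(C)(C)C)C(C=O)Cc1c(C)ccc(OC(C)=O)c1C
F6 | step 4 | racemic 2-[(3-acetoxy-2,6-dimethylphenyl)methyl]-4-tert-butoxy-3-(tert-butoxycarbonyl)-4-oxobutanoic acid | CC(C)(C)OC(=O)C(C(=O)OC(C)(C)C)C(C(=O)O)Cc1c(C)ccc(OC(C)=O)c1C
F7 | step 4 | 1-phenylethan-1-aminium (2R)-2-[(3-acetoxy-2,6-dimethylphenyl)methyl]-4-tert-butoxy-3-(tert-butoxycarbonyl)-4-oxobutanoate (configuration of the amine not encoded in the SMILES) | CC(C)(C)OC(=O)C(C(=O)OC(C)(C)C)[C@H](C(=O)[O-])Cc1c(C)ccc(OC(C)=O)c1C.CC([NH3+])c1ccccc1
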